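Labdane numbering, as in the target, is used throughout. The oxolan-3-one ring (O, C9, C11, C12, C13) holds the array C12=O/C13/C16–O, the retron of an epoxy-ketone acyl shift. It is therefore taken from a six-membered 2,3-dihydropyran-4-one (O, C9, C11, C12, C16, C13), closed in matched polarity by attack of the native 9α-OH on a linear diynone. Epoxidation of C13=C16 and a Lewis-acid 1,2-shift of acyl carbon C12 from C16 to C13 expel C16 as a formyl group, contract the ring and create the quaternary spiro centre C13, whose formyl and ethynyl arms later become the dihydrofuran. (+)-Marrubiin supplies the decalin and the C9–O bond.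

Key step: step 7

Assumption: (+)-marrubiin is taken as a purchasable chiral-pool compound whose centres C4, C5, C6, C8, C9 and C10 have the configuration of the target (19β-carbonyl, 6β-O, 8α-Me, 9α-O).

Step 1
Reactants: 1 (+)-marrubiin
Product: 3 14,15,16-trinorlabdane-13,9α:19,6β-diolide (spiro γ-lactone on C9), via hydroxy acid 2 (not isolated)
Conditions: RuCl3 (5 mol%), NaIO4 (excess), EtOAc/MeCN/H2O, rt
Reagents that add atoms: sodium periodate, [Na+].[O-]I(=O)(=O)=O
Why: Catalytic RuO4 oxidation degrades the electron-rich furan to the C13 carboxylic acid, which lactonises on the untouched tertiary 9α-OH, so the C9–O stereocentre is carried on unchanged.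

Step 2
Reactants: 3 trinor dilactone
Product: 4 12-hydroxy-14,15,16-trinorlabdane-13,9α:19,6β-diolide (C12 epimers)
Conditions: KN(SiMe3)2, THF, −78 °C; 2-(phenylsulfonyl)-3-phenyloxaziridine; AcOH quench
Reagents that add atoms: 2-(phenylsulfonyl)-3-phenyloxaziridine, O=S(=O)(c1ccccc1)N1OC1c1ccccc1
Why: Only the spiro lactone has α-hydrogens (C4 is quaternary), so the Davis enolate hydroxylation is regiospecific, and the C12 configuration does not matter because C12 becomes sp2.

Step 3
Reactants: 4 12-hydroxy dilactone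
Product: 6 9α-hydroxy-12-oxo-13,14,15,16-tetranorlabdan-19,6β-olide (β-hydroxy aldehyde), via lithium carboxylate 5 (not isolated)
Conditions: LiOH (1.1 equiv), THF/H2O, 0 °C; concentrate; Pb(OAc)4, CH2Cl2/MeOH, −20 °C
Reagents that add atoms: none
Why: The activated α-hydroxy lactone is saponified in preference to the very hindered 19,6-lactone, and oxidative decarboxylation of the α-hydroxy acid (Pb(OAc)4 cleavage) removes C13 as CO2 and leaves C12 as the aldehyde.

Step 4
Reactants: 6 β-hydroxy aldehyde; 7 1,4-bis(trimethylsilyl)buta-1,3-diyne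
Product: 8 9α,12-dihydroxy-12-[4-(trimethylsilyl)buta-1,3-diynyl]-13,14,15,16-tetranorlabdan-19,6β-olide (C12 epimers)
Conditions: 7, MeLi·LiBr, THF, 0 °C; then 6 (0.45 equiv), −78 °C; AcOH quench
Reagents that add atoms: 7 1,4-bis(trimethylsilyl)buta-1,3-diyne, C[Si](C)(C)C#CC#C[Si](C)(C)C
Why: Mono-desilylation of 7 gives the lithium diynide, whose 1,2-addition to the unhindered aldehyde is far faster than attack on the neopentyl lactone and brings in C16, C13, C14 and C15 as one linear chain.

Step 5
Reactants: 8 diynyl carbinol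
Product: 9 9α-hydroxy-12-oxo diynone (C12(=O)–C16≡C13–C14≡C15–SiMe3)
Conditions: activated MnO2, CH2Cl2, rt
Reagents that add atoms: none
Why: MnO2 oxidises only the propargylic secondary alcohol under neutral conditions, so the tertiary 9-OH stays and retro-aldol cleavage is avoided.

Step 6
Reactants: 9 diynone
Product: 11 spiro 6-ethynyl-2,3-dihydropyran-4-one (O9 bound to C13 and C16H=C13), via silylated pyranone 10 (not isolated)
Conditions: AuCl (5 mol%), CH2Cl2, rt; then Bu4NF, AcOH, THF, 0 °C
Reagents that add atoms: none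
Why: The gold-catalysed 6-endo-dig cycloisomerisation of a β-hydroxy ynone places O9 on the β-carbon C13 as Michael polarity demands, and buffered fluoride then protodesilylates the alkyne without opening the vinylogous ester.

Step 7
Reactants: 11 ethynyl dihydropyranone
Product: 13 (13R)-spiro 2-ethynyl-2-formyloxolan-3-one, via epoxide 12 (not isolated)
Conditions: dimethyldioxirane (acetone solution), trans-N,N'-bis(3,5-di-tert-butylsalicylidene)-1,2-cyclohexanediaminomanganese chloride (10 mol%, enantiomer as required for 12), CH2Cl2, −20 °C; volatiles removed; BF3·OEt2 (0.3 equiv), CH2Cl2, −78 °C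
Reagents that add atoms: dimethyldioxirane, CC1(C)OO1
Why: Oxygen-atom transfer from the oxomanganese salen species (Jacobsen–Katsuki epoxidation, known for the enol-ether bond of chromone-type vinylogous esters) gives alkoxy-epoxide 12; BF3 then opens its C13–O bond, the only one that leads to a cation stabilised by O9 and the ethynyl group and not placed next to the carbonyl. Acyl carbon C12 migrates from C16 to C13 on the face opposite the departing oxygen while C16 collapses to the formyl group, the Lewis-acid epoxy-ketone to β-dicarbonyl rearrangement that turns isophorone oxide into 2-formyl-2,4,4-trimethylcyclopentanone. The oxolane ring is thus closed not by a cyclisation but by a 1,2-shift: bond C12–C13 forms as C12–C16 breaks, so the oxane loses C16 and becomes five-membered. C13 is the only new stereocentre that survives; it is formed with inversion from the epoxide carbon, so oxygen delivery to the face of C13=C16 that lies syn to C8 and anti to C10 gives 13R. Because the C8 and C10 flanks of the spiro centre shield the two faces almost equally, the facial choice is left to the catalyst enantiomer (the route is written for the one that gives 12; both are equally available). The step needs the acyl shift to beat hydride shift and loss of the C16 proton, which the better migratory aptitude of acyl, the absence of any base and −78 °C should secure.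

Step 8
Reactants: 13 keto aldehyde
Product: 14 12-triisopropylsilyl enol ether (C11=C12) of 13
Conditions: TIPSOTf, Et3N, CH2Cl2, −78 to 0 °C
Reagents that add atoms: triisopropylsilyl triflate, CC(C)[Si](C(C)C)(C(C)C)OS(=O)(=O)C(F)(F)F
Why: Soft enolisation can occur only toward C11 (C13 is quaternary and the aldehyde has no α-hydrogen), so the ketone alone is masked as a hydride-stable silyl enol ether.

Step 9
Reactants: 14 silyl enol ether aldehyde
Product: 15 6β,16,19-triol (C16H2OH and ethynyl on C13 and enol ether kept)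
Conditions: LiAlH4, THF, 0 °C to rt; Rochelle salt work-up
Reagents that add atoms: none
Why: Hydride reduction takes the formyl group to C16H2OH and the 19,6-lactone to the 6β,19-diol in one operation, while the bulky enol silane and the deprotonated terminal alkyne are left alone.

Step 10
Reactants: 15 alkynyl triol
Product: 16 12-triisopropylsilyl enol ether of the target (2,3-dihydrofuran closed)
Conditions: Mo(CO)6 (25 mol%), Me3NO (25 mol%), Et3N/Et2O, rt
Reagents that add atoms: none
Why: In this alkynol cycloisomerisation through a molybdenum vinylidene, the C16–OH of the 3-butyn-1-ol unit adds to C15 (formal 5-endo closure) under basic conditions that suit the enol ethers, and the 6- and 19-OH groups are too remote to compete.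

Step 11
Reactants: 16 silyl enol ether
Product: 17 target CNP0176827.1
Conditions: Bu4NF, AcOH (1:1), THF, 0 °C
Reagents that add atoms: none
Why: Fluoride cleaves the silyl enol ether, and the acetic acid buffer protonates the enolate at C11 before β-elimination of O9 can start and is too weak to touch the alkyl enol ether.

Compound list
1 | (+)-marrubiin (15,16-epoxy-9α-hydroxylabda-13(16),14-dien-19,6β-olide) | C[C@@H]1C[C@@H](O3)[C@H]2[C@@](C)(C3=O)CCC[C@]2(C)[C@@]1(O)CCc1ccoc1 | starting material
2 | 9α-hydroxy-19,6β-olido-14,15,16-trinorlabdan-13-oic acid | C[C@@H]1C[C@@H](O3)[C@H]2[C@@](C)(C3=O)CCC[C@]2(C)[C@@]1(O)CCC(=O)O | intermediate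
3 | 14,15,16-trinorlabdane-13,9α:19,6β-diolide | C[C@@H]1C[C@@H](O3)[C@H]2[C@@](C)(C3=O)CCC[C@]2(C)[C@@]14CCC(=O)O4 | intermediate
4 | 12-hydroxy derivative of 3 (C12 epimers) | C[C@@H]1C[C@@H](O3)[C@H]2[C@@](C)(C3=O)CCC[C@]2(C)[C@@]14CC(O)C(=O)O4 | intermediate
5 | lithium 9α,12-dihydroxy-19,6β-olido-14,15,16-trinorlabdan-13-oate | C[C@@H]1C[C@@H](O3)[C@H]2[C@@](C)(C3=O)CCC[C@]2(C)[C@@]1(O)CC(O)C(=O)[O-].[Li+] | intermediate
6 | 9α-hydroxy-12-oxo-13,14,15,16-tetranorlabdan-19,6β-olide | C[C@@H]1C[C@@H](O3)[C@H]2[C@@](C)(C3=O)CCC[C@]2(C)[C@@]1(O)CC=O | intermediate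
7 | 1,4-bis(trimethylsilyl)buta-1,3-diyne | C[Si](C)(C)C#CC#C[Si](C)(C)C | starting material
8 | diynyl carbinol (C12 epimers) | C[C@@H]1C[C@@H](O3)[C@H]2[C@@](C)(C3=O)CCC[C@]2(C)[C@@]1(O)CC(O)C#CC#C[Si](C)(C)C | intermediate
9 | β-hydroxy diynone | C[C@@H]1C[C@@H](O3)[C@H]2[C@@](C)(C3=O)CCC[C@]2(C)[C@@]1(O)CC(=O)C#CC#C[Si](C)(C)C | intermediate
10 | spiro 6-[(trimethylsilyl)ethynyl]-2,3-dihydropyran-4-one | C[C@@H]1C[C@@H](O3)[C@H]2[C@@](C)(C3=O)CCC[C@]2(C)[C@@]14CC(=O)C=C(C#C[Si](C)(C)C)O4 | intermediate
11 | spiro 6-ethynyl-2,3-dihydropyran-4-one | C[C@@H]1C[C@@H](O3)[C@H]2[C@@](C)(C3=O)CCC[C@]2(C)[C@@]14CC(=O)C=C(C#C)O4 | intermediate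
12 | 13,16-epoxide of 11 (oxygen on the face syn to C8) | C[C@@H]1C[C@@H](O3)[C@H]2[C@@](C)(C3=O)CCC[C@]2(C)[C@@]14CC(=O)[C@H]5O[C@@]5(C#C)O4 | intermediate
13 | (13R)-spiro 2-ethynyl-2-formyloxolan-3-one | C[C@@H]1C[C@@H](O3)[C@H]2[C@@](C)(C3=O)CCC[C@]2(C)[C@@]14CC(=O)[C@](C=O)(C#C)O4 | intermediate
14 | 12-O-triisopropylsilyl enol ether of 13 | C[C@@H]1C[C@@H](O3)[C@H]2[C@@](C)(C3=O)CCC[C@]2(C)[C@@]14C=C(O[Si](C(C)C)(C(C)C)C(C)C)[C@](C=O)(C#C)O4 | intermediate
15 | 6β,16,19-triol with 13-ethynyl group and 12-O-TIPS enol ether | C[C@@H]1C[C@@H](O)[C@H]2[C@@](C)(CO)CCC[C@]2(C)[C@@]14C=C(O[Si](C(C)C)(C(C)C)C(C)C)[C@](CO)(C#C)O4 | intermediate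
16 | 12-O-triisopropylsilyl enol ether of the target | C[C@@H]1C[C@@H](O)[C@H]2[C@@](C)(CO)CCC[C@]2(C)[C@@]14C=C(O[Si](C(C)C)(C(C)C)C(C)C)[C@]5(C=COC5)O4 | intermediate
17 | CNP0176827.1 ((13R)-9α,13:15,16-diepoxy-6β,19-dihydroxylabd-14-en-12-one) | C[C@@H]1C[C@@H](O)[C@H]2[C@@](C)(CO)CCC[C@]2(C)[C@@]12CC(=O)[C@]1(C=COC1)O2 | target

Total step count: 11. Longest linear sequence: 11.

Steps most likely to fail

Step 7. Loss of the C16 proton from the oxocarbenium ion may outrun the acyl shift, and oxygen transfer may show poor facial selectivity. The fallback sets out from 11 and comes back at 15.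
- Uncatalysed dimethyldioxirane oxidation is deliberately run through proton loss to the 5-hydroxypyranone F1.
- O-Methylation (MeI, K2CO3, acetone) gives the 5-methoxypyranone F2, whose fully substituted enol-ether bond has no proton to lose.
- The same catalyst-controlled epoxidation (catalyst enantiomer chosen for the required face) and BF3 treatment then send C12 to C13 and turn C16 into the methyl ester of β-keto ester F3.
- TIPSOTf/Et3N gives silyl enol ether F4, and LiAlH4 reduces ester and lactone together to 15.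

Step 4. Retro-aldol cleavage of the lithium alkoxide of 6 may occur before the acetylide adds. The fallback sets out from 4 and comes back at 9.
- Dess–Martin oxidation gives the α-keto lactone F5.
- H2O2/NaHCO3 cleaves it to the β-hydroxy acid F6.
- PhSO2Cl/pyridine closes the spiro β-lactone F7.
- Acyl–oxygen opening with lithium 4-(trimethylsilyl)butadiynide at −78 °C gives 9 directly, so no free β-hydroxy aldehyde is ever handled.

Step 10. The vinylidene may form slowly at the alkyne beside the quaternary C13, or be consumed before ring closure. The fallback sets out from 15 and comes back at 17.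
- Hydroboration of the terminal alkyne with excess dicyclohexylborane and NaBO3 oxidation give the C15 aldehyde, which closes to the lactol F8.
- TMSOTf/iPr2NEt silylates all hydroxyl groups and eliminates the lactol silyl acetal to the dihydrofuran bis(trimethylsilyl) ether F9.
- The buffered fluoride of step 11 removes all three silyl groups to give 17.

Further compounds
F1 | step 7 | spiro 6-ethynyl-5-hydroxy-2,3-dihydropyran-4-one | C[C@@H]1C[C@@H](O3)[C@H]2[C@@](C)(C3=O)CCC[C@]2(C)[C@@]14CC(=O)C(O)=C(C#C)O4
F2 | step 7 | spiro 6-ethynyl-5-methoxy-2,3-dihydropyran-4-one | C[C@@H]1C[C@@H](O3)[C@H]2[C@@](C)(C3=O)CCC[C@]2(C)[C@@]14CC(=O)C(OC)=C(C#C)O4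
F3 | step 7 | (13S)-spiro methyl 2-ethynyl-3-oxooxolane-2-carboxylate | C[C@@H]1C[C@@H](O3)[C@H]2[C@@](C)(C3=O)CCC[C@]2(C)[C@@]14CC(=O)[C@](C(=O)OC)(C#C)O4
F4 | step 7 | 12-O-triisopropylsilyl enol ether of F3 | C[C@@H]1C[C@@H](O3)[C@H]2[C@@](C)(C3=O)CCC[C@]2(C)[C@@]14C=C(O[Si](C(C)C)(C(C)C)C(C)C)[C@](C(=O)OC)(C#C)O4
F5 | step 4 | 12-oxo-14,15,16-trinorlabdane-13,9α:19,6β-diolide | C[C@@H]1C[C@@H](O3)[C@H]2[C@@](C)(C3=O)CCC[C@]2(C)[C@@]14CC(=O)C(=O)O4
F6 | step 4 | 9α-hydroxy-19,6β-olido-13,14,15,16-tetranorlabdan-12-oic acid | C[C@@H]1C[C@@H](O3)[C@H]2[C@@](C)(C3=O)CCC[C@]2(C)[C@@]1(O)CC(=O)O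
F7 | step 4 | 13,14,15,16-tetranorlabdane-12,9α:19,6β-diolide (spiro β-lactone) | C[C@@H]1C[C@@H](O3)[C@H]2[C@@](C)(C3=O)CCC[C@]2(C)[C@@]14CC(=O)O4
F8 | step 10 | 15-lactol of the 12-O-TIPS enol ether (C15 epimers) | C[C@@H]1C[C@@H](O)[C@H]2[C@@](C)(CO)CCC[C@]2(C)[C@@]14C=C(O[Si](C(C)C)(C(C)C)C(C)C)[C@]5(CC(O)OC5)O4
F9 | step 10 | 6,19-bis(trimethylsilyl) ether of 16 | C[C@@H]1C[C@@H](O[Si](C)(C)C)[C@H]2[C@@](C)(CO[Si](C)(C)C)CCC[C@]2(C)[C@@]14C=C(O[Si](C(C)C)(C(C)C)C(C)C)[C@]5(C=COC5)O4
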